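The butyrolactone is disconnected at O1–C2 and its C5 methylene is raised to a formyl group. This leads back to an acyclic formyl acid bearing the ring A benzyl on C4 and the ring B benzyl on C3, usable as a mixture of all four stereoisomers. The feature exploited is that C5, the ring OCH2 carbon, adjoins stereocentre C4: as CHO it renders C4–H exchangeable, whereas C3 lies alpha to the C2 carbonyl. One telescoped operation (ketoreductase dynamic kinetic resolution, acid-induced ring closure, base equilibration) therefore funnels every isomer into the (3R,4R)-lactone. The precursor arises from an Ireland–Claisen rearrangement followed by vinyl cleavage. Hydrogenolysis of three benzyl ethers completes the synthesis.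

Key step: step 8

Remark 1: the formyl acid is drawn open-chain; in acidic or neutral media it rests largely as its cyclic 5-hydroxylactone tautomer, which is treated as the same compound.
Remark 2: lactone numbering (O1, C2 carbonyl, C3, C4, C5) is also used for the corresponding atoms of the open-chain compounds.
Remark 3: it is assumed that screening a commercial ketoreductase panel provides a variant that accepts the 4R epimers of both C3 series.
Remark 4: all three phenols stay benzylated until the end because the free ring B catechol would be oxidised in buffer at pH 9 and under DBU. No hydrogenation or dissolving-metal step precedes step 9, so these ethers are never at risk.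

Step 1
Reactants: 1 5-hydroxyvanillin (3,4-dihydroxy-5-methoxybenzaldehyde)
Product: 2 3,4-bis(benzyloxy)-5-methoxybenzaldehyde
Conditions: BnBr (2.3 equiv), K2CO3, DMF, 60 °C, N2
Reagents that add atoms: benzyl bromide, BrCc1ccccc1
Why: Williamson ether synthesis in which carbonate deprotonates both catechol hydroxyls and the phenoxides displace bromide from the benzylic halide by SN2, the aldehyde being inert and no stereocentre being involved.

Step 2
Reactants: 2 3,4-bis(benzyloxy)-5-methoxybenzaldehyde; 3 Meldrum's acid (2,2-dimethyl-1,3-dioxane-4,6-dione)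
Product: 6 3-[3,4-bis(benzyloxy)-5-methoxyphenyl]propanoic acid, via arylidene Meldrum's acid 4 (not isolated), via benzyl Meldrum's acid 5 (not isolated)
Conditions: HCO2H/Et3N (5:2), 95–100 °C; aq. HCl work-up
Reagents that add atoms: water, O
Why: Knoevenagel condensation gives the strongly electrophilic arylidene 4, formate transfers hydride to its benzylic carbon (transfer conjugate reduction), and at this temperature water opens the dioxanedione of 5 with loss of acetone and CO2, a known metal-free one-pot conversion of aryl aldehydes into 3-arylpropanoic acids that spares the benzyl ethers.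

Step 3
Reactants: 7 eugenol (4-allyl-2-methoxyphenol)
Product: 8 4-allyl-1-(benzyloxy)-2-methoxybenzene
Conditions: BnBr (1.1 equiv), K2CO3, acetone, reflux
Reagents that add atoms: benzyl bromide, BrCc1ccccc1
Why: Williamson ether synthesis on the single phenol, the allyl group being inert to carbonate at this temperature.

Step 4
Reactants: 8 4-allyl-1-(benzyloxy)-2-methoxybenzene; 9 (Z)-but-2-ene-1,4-diol
Product: 10 (E)-4-[4-(benzyloxy)-3-methoxyphenyl]but-2-en-1-ol
Conditions: 9 (3 equiv), second-generation Grubbs catalyst RuCl2(=CHPh)(PCy3)(SIMes) (2 mol%), 1,4-benzoquinone (10 mol%), CH2Cl2, 40 °C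
Reagents that add atoms: none
Why: Olefin cross metathesis between a terminal allylarene and an excess of a symmetrical internal allylic diol, a pairing known for eugenol-type arenes, in which every productive exchange installs the CH–CH2OH terminus, benzoquinone suppresses double-bond migration, and the alkene geometry (mainly E) is of no consequence because all stereochemical information is levelled in step 8.

Step 5
Reactants: 6 3-[3,4-bis(benzyloxy)-5-methoxyphenyl]propanoic acid; 10 (E)-4-[4-(benzyloxy)-3-methoxyphenyl]but-2-en-1-ol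
Product: 11 (E)-4-[4-(benzyloxy)-3-methoxyphenyl]but-2-en-1-yl 3-[3,4-bis(benzyloxy)-5-methoxyphenyl]propanoate
Conditions: EDC·HCl, DMAP (cat.), CH2Cl2, 0 °C to rt
Reagents that add atoms: none
Why: Steglich-type carbodiimide esterification of an unhindered acid and a primary allylic alcohol under near-neutral conditions that leave the skipped aryl–alkene unit in place.

Step 6
Reactants: 11 (E)-4-[4-(benzyloxy)-3-methoxyphenyl]but-2-en-1-yl 3-[3,4-bis(benzyloxy)-5-methoxyphenyl]propanoate
Product: 14 2-{[3,4-bis(benzyloxy)-5-methoxyphenyl]methyl}-3-{[4-(benzyloxy)-3-methoxyphenyl]methyl}pent-4-enoic acid (all four stereoisomers), via silyl ketene acetal 12 (not isolated), via trimethylsilyl ester 13 (not isolated)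
Conditions: TMSCl (present from the start), LiN(iPr)2 (LDA, commercial solution), THF, −78 °C; then rt to 55 °C; 1 M HCl work-up
Reagents that add atoms: none
Why: Ireland–Claisen rearrangement in which the ester is enolised and silylated in situ and the silyl ketene acetal undergoes a [3,3]-sigmatropic shift through a six-membered cyclic transition state, forming the C3–C4 bond with the vinyl group (the future C5) on C4, and both new stereocentres may form unselectively because C4 is reset and C3 equilibrated in step 8.

Step 7
Reactants: 14 2-{[3,4-bis(benzyloxy)-5-methoxyphenyl]methyl}-3-{[4-(benzyloxy)-3-methoxyphenyl]methyl}pent-4-enoic acid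
Product: 16 4-[4-(benzyloxy)-3-methoxyphenyl]-2-{[3,4-bis(benzyloxy)-5-methoxyphenyl]methyl}-3-formylbutanoic acid (all four stereoisomers), via diol acid 15 (not isolated)
Conditions: K2OsO4·2H2O (2 mol%), NaIO4 (4 equiv), 2,6-lutidine (3 equiv), 1,4-dioxane/H2O (3:1), rt; citric acid work-up
Reagents that add atoms: sodium periodate (oxygen relayed through OsO4), [Na+].[O-]I(=O)(=O)=O
Why: Lemieux–Johnson oxidation in which catalytic OsO4 dihydroxylates the only alkene and periodate cleaves the terminal diol at once, lutidine holding the acid as carboxylate so that it does not lactonise onto the diol, while the aryl ethers are inert to both oxidants.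

Step 8
Reactants: 16 4-[4-(benzyloxy)-3-methoxyphenyl]-2-{[3,4-bis(benzyloxy)-5-methoxyphenyl]methyl}-3-formylbutanoic acid
Product: 19 (3R,4R)-4-{[4-(benzyloxy)-3-methoxyphenyl]methyl}-3-{[3,4-bis(benzyloxy)-5-methoxyphenyl]methyl}oxolan-2-one, via (3R)-hydroxy acid 17 (not isolated), via (4R)-lactone epimer pair 18 (not isolated)
Conditions: (a) ketoreductase (NADPH-dependent, from panel screening), NADP+ (cat.), iPrOH (15 vol%), DMSO (5 vol%), 0.2 M glycine/NaOH buffer pH 9.0, 35 °C, N2 sweep; (b) 2 M HCl to pH 2, extraction into toluene, TsOH·H2O (1 mol%), 50 °C; (c) DBU (0.5 equiv), toluene, 100 °C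
Reagents that add atoms: none
Why: At pH 9 the substrate is the open formyl carboxylate, whose C4–H exchanges through the enol and through the imine/enamine formed with glycine, so the 4R and 4S epimers of both C3 series interconvert while the enzyme delivers hydride from NADPH (recycled by the same enzyme at the expense of iPrOH, which forms no acid and so leaves the pH in the exchange window) to C5 of the 4R epimers only. The closest known reaction type is the reductive dynamic kinetic resolution of racemic alpha-branched aldehydes with alcohol dehydrogenases or ketoreductases, here applied to a larger aldehyde. Protonation of 17 starts a 5-exo-trig acyl substitution in which the C5 hydroxyl attacks C2 and water leaves, forming O1–C2 and closing the only new ring. C4 is controlled by the enzyme pocket through its choice of epimer (C5 itself is not stereogenic) and is frozen as soon as C5 is an alcohol, whereas C3 is controlled by thermodynamics, since DBU enolises the lactone reversibly until the two benzyl arms stand trans, which for 4R means 3R. The step needs C4 exchange to outrun reduction of the 4S epimers and needs recognition of C4 that is blind to C3; the substrate supports both because the two arms on C4 differ sharply (a flat neutral benzyl against a branched arm with an anionic carboxylate), the carboxylate keeps the aldehyde unmasked and the salt dispersible in the aqueous alcohol, and no other group is reducible or enolisable under these conditions.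

Step 9
Reactants: 19 (3R,4R)-4-{[4-(benzyloxy)-3-methoxyphenyl]methyl}-3-{[3,4-bis(benzyloxy)-5-methoxyphenyl]methyl}oxolan-2-one
Product: 20 (−)-thujaplicatin, (3R,4R)-3-[(3,4-dihydroxy-5-methoxyphenyl)methyl]-4-[(4-hydroxy-3-methoxyphenyl)methyl]oxolan-2-one
Conditions: H2 (1 atm), Pd/C (10 wt%), EtOAc/EtOH (1:1), rt; work-up under N2
Reagents that add atoms: none
Why: Catalytic hydrogenolysis cleaves the three O–CH2Ph bonds of the aryl benzyl ethers, while the lactone, the methyl ethers and the ArCH2–C bonds are inert and the neutral medium leaves both stereocentres untouched.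

Compound list
1 | 5-hydroxyvanillin (3,4-dihydroxy-5-methoxybenzaldehyde) | COc1cc(C=O)cc(O)c1O | starting material
2 | 3,4-bis(benzyloxy)-5-methoxybenzaldehyde | COc1cc(C=O)cc(OCc2ccccc2)c1OCc1ccccc1 | intermediate
3 | Meldrum's acid (2,2-dimethyl-1,3-dioxane-4,6-dione) | CC1(C)OC(=O)CC(=O)O1 | starting material
4 | 5-{[3,4-bis(benzyloxy)-5-methoxyphenyl]methylidene}-2,2-dimethyl-1,3-dioxane-4,6-dione | COc1cc(C=C2C(=O)OC(C)(C)OC2=O)cc(OCc2ccccc2)c1OCc1ccccc1 | intermediate
5 | 5-{[3,4-bis(benzyloxy)-5-methoxyphenyl]methyl}-2,2-dimethyl-1,3-dioxane-4,6-dione | COc1cc(CC2C(=O)OC(C)(C)OC2=O)cc(OCc2ccccc2)c1OCc1ccccc1 | intermediate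
6 | 3-[3,4-bis(benzyloxy)-5-methoxyphenyl]propanoic acid | COc1cc(CCC(=O)O)cc(OCc2ccccc2)c1OCc1ccccc1 | intermediate
7 | eugenol (4-allyl-2-methoxyphenol) | COc1cc(CC=C)ccc1O | starting material
8 | 4-allyl-1-(benzyloxy)-2-methoxybenzene | COc1cc(CC=C)ccc1OCc1ccccc1 | intermediate
9 | (Z)-but-2-ene-1,4-diol | OC/C=C\CO | starting material
10 | (E)-4-[4-(benzyloxy)-3-methoxyphenyl]but-2-en-1-ol | COc1cc(C/C=C/CO)ccc1OCc1ccccc1 | intermediate
11 | (E)-4-[4-(benzyloxy)-3-methoxyphenyl]but-2-en-1-yl 3-[3,4-bis(benzyloxy)-5-methoxyphenyl]propanoate | COc1cc(C/C=C/COC(=O)CCc2cc(OC)c(OCc3ccccc3)c(OCc3ccccc3)c2)ccc1OCc1ccccc1 | intermediate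
12 | trimethylsilyl ketene acetal of 11 (ketene acetal geometry undefined) | COc1cc(C/C=C/COC(O[Si](C)(C)C)=CCc2cc(OC)c(OCc3ccccc3)c(OCc3ccccc3)c2)ccc1OCc1ccccc1 | intermediate
13 | trimethylsilyl ester of 14 (all four stereoisomers) | C=CC(Cc1ccc(OCc2ccccc2)c(OC)c1)C(Cc1cc(OC)c(OCc2ccccc2)c(OCc2ccccc2)c1)C(=O)O[Si](C)(C)C | intermediate
14 | 2-{[3,4-bis(benzyloxy)-5-methoxyphenyl]methyl}-3-{[4-(benzyloxy)-3-methoxyphenyl]methyl}pent-4-enoic acid (all four stereoisomers) | C=CC(Cc1ccc(OCc2ccccc2)c(OC)c1)C(Cc1cc(OC)c(OCc2ccccc2)c(OCc2ccccc2)c1)C(=O)O | intermediate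
15 | 2-{[3,4-bis(benzyloxy)-5-methoxyphenyl]methyl}-3-{[4-(benzyloxy)-3-methoxyphenyl]methyl}-4,5-dihydroxypentanoic acid (stereoisomer mixture) | OCC(O)C(Cc1ccc(OCc2ccccc2)c(OC)c1)C(Cc1cc(OC)c(OCc2ccccc2)c(OCc2ccccc2)c1)C(=O)O | intermediate
16 | 4-[4-(benzyloxy)-3-methoxyphenyl]-2-{[3,4-bis(benzyloxy)-5-methoxyphenyl]methyl}-3-formylbutanoic acid (all four stereoisomers) | OC(=O)C(Cc1cc(OCc2ccccc2)c(OCc2ccccc2)c(OC)c1)C(C=O)Cc1ccc(OCc2ccccc2)c(OC)c1 | intermediate
17 | (3R)-4-[4-(benzyloxy)-3-methoxyphenyl]-2-{[3,4-bis(benzyloxy)-5-methoxyphenyl]methyl}-3-(hydroxymethyl)butanoic acid, both C2 epimers | OC(=O)C(Cc1cc(OCc2ccccc2)c(OCc2ccccc2)c(OC)c1)[C@H](CO)Cc1ccc(OCc2ccccc2)c(OC)c1 | intermediate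
18 | (4R)-4-{[4-(benzyloxy)-3-methoxyphenyl]methyl}-3-{[3,4-bis(benzyloxy)-5-methoxyphenyl]methyl}oxolan-2-one, both C3 epimers | COc1cc(C[C@H]2COC(=O)C2Cc2cc(OCc3ccccc3)c(OCc3ccccc3)c(OC)c2)ccc1OCc1ccccc1 | intermediate
19 | (3R,4R)-4-{[4-(benzyloxy)-3-methoxyphenyl]methyl}-3-{[3,4-bis(benzyloxy)-5-methoxyphenyl]methyl}oxolan-2-one | COc1cc(C[C@H]2COC(=O)[C@@H]2Cc2cc(OCc3ccccc3)c(OCc3ccccc3)c(OC)c2)ccc1OCc1ccccc1 | intermediate
20 | (−)-thujaplicatin, (3R,4R)-3-[(3,4-dihydroxy-5-methoxyphenyl)methyl]-4-[(4-hydroxy-3-methoxyphenyl)methyl]oxolan-2-one | COc1cc(C[C@H]2COC(=O)[C@@H]2Cc2cc(O)c(O)c(OC)c2)ccc1O | target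

Total step count: 9.
Longest linear sequence: 7 steps (3, 4, 5, 6, 7, 8, 9; the branch 1, 2, 5, 6, 7, 8, 9 is equally long).

Steps most likely to fail

Step 8. Exchange at C4 of a purely aliphatic alpha-branched aldehyde may be too slow to keep the enzyme supplied. Alternatively, the enzyme may tell the C4 epimers apart in only one of the two C3 series. Either failure would stall conversion or erode enantiomeric purity. The fallback gives up stereoconvergence in favour of resolution and sets out from 16. Reduction with NaBH4 in THF/aqueous NaOH followed by acidic work-up should give the stereorandom lactone F1. DBU in hot toluene should level this to the racemic trans-lactone F2. Preparative chromatography on a chiral stationary phase (amylose carbamate, supercritical CO2/MeOH) should then separate the (3R,4R) half, and the route is rejoined at 19.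

Step 7. The transient diol may close onto the carboxyl group, which would hide the secondary hydroxyl from periodate and stop the cleavage. The fallback is a cleavage with no diol stage and sets out from 14. Ozonolysis is run in CH2Cl2 at −78 °C, with Sudan red 7B as end-point indicator so that the alkoxyarenes are spared. It should lead, by capture of the carbonyl oxide by the neighbouring carboxyl group, to the 5-hydroperoxylactone F3. Me2S reduces F3 to the ring tautomer of the formyl acid, and the route is rejoined at 16.

Step 4. Ruthenium hydride decomposition products may shift the allyl double bond into conjugation with ring A, and 8 may undergo self-metathesis. Both processes would consume the arene. The fallback builds the four-carbon arm by carbonyl olefination and sets out from 8. Lemieux–Johnson cleavage (K2OsO4·2H2O, NaIO4, 2,6-lutidine) should give the arylacetaldehyde F4. A Wittig reaction with Ph3P=CHCO2Et in CH2Cl2, under neutral conditions that do not move the alkene toward the ring, should give the ethyl (E)-but-2-enoate F5. Reduction with iBu2AlH in CH2Cl2 at −78 °C rejoins the route at 10.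

Further compounds
F1 | step 8 | 4-{[4-(benzyloxy)-3-methoxyphenyl]methyl}-3-{[3,4-bis(benzyloxy)-5-methoxyphenyl]methyl}oxolan-2-one, all four stereoisomers | COc1cc(CC2COC(=O)C2Cc2cc(OCc3ccccc3)c(OCc3ccccc3)c(OC)c2)ccc1OCc1ccccc1
F2 | step 8 | racemic trans-lactone, (3R,4R) and (3S,4S) forms in equal parts | COc1cc(C[C@H]2COC(=O)[C@@H]2Cc2cc(OCc3ccccc3)c(OCc3ccccc3)c(OC)c2)ccc1OCc1ccccc1.COc1cc(C[C@@H]2COC(=O)[C@H]2Cc2cc(OCc3ccccc3)c(OCc3ccccc3)c(OC)c2)ccc1OCc1ccccc1
F3 | step 7 | 4-{[4-(benzyloxy)-3-methoxyphenyl]methyl}-3-{[3,4-bis(benzyloxy)-5-methoxyphenyl]methyl}-5-hydroperoxyoxolan-2-one, stereoisomer mixture | COc1cc(CC2C(OO)OC(=O)C2Cc2cc(OCc3ccccc3)c(OCc3ccccc3)c(OC)c2)ccc1OCc1ccccc1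
F4 | step 4 | 2-[4-(benzyloxy)-3-methoxyphenyl]acetaldehyde | COc1cc(CC=O)ccc1OCc1ccccc1
F5 | step 4 | ethyl (E)-4-[4-(benzyloxy)-3-methoxyphenyl]but-2-enoate | CCOC(=O)/C=C/Cc1ccc(OCc2ccccc2)c(OC)c1
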